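## Structural features

Compound 31 is a germacrane: a ten-membered carbocycle (C1–C10) with an E trisubstituted alkene C1=C10 (methyl C14 on C10), an isopropyl group on C7 (C11–C13) and a methyl-bearing oxirane fused across C4–C5 (methyl C15), i.e. an 11-oxabicyclo[8.1.0]undecene. The oxirane is cis-fused (C3 and C6 on the same side), which is the oxidation pattern of a 4Z alkene. Five stereocentres are contiguous, C4 to C8 (4S,5R,6R,7R,8S): the oxirane oxygen, the C6 acetoxy group and the C7 isopropyl group lie on one face of the ring and the C8 senecioyloxy group on the other. Two different esters sit on O6 and O8 in a 1,3-relation, so they must be introduced one at a time, and they can exchange places if O8 is ever a free alkoxide. The 4,5-epoxide and the C1=C10 alkene face each other across the ring and cyclise transannularly under protic or Lewis acid; the senecioate can slip out of conjugation with amine bases; any C6 ketone precursor has an epimerisable C7 and a β-oxygen at C8 that can be eliminated. The real difficulty is the strained ten-membered ring with its E alkene, and the relay of configuration from C8 to C7 and on to C4–C6 in a ring whose conformation is hard to foresee. The feature used is the C6 carbinol next to C7 with its three-carbon branch: with isopropyl read as isopropenyl (C11=C12), the unit C6(OH)–C7–C11=C12 is a homoallylic alcohol, and with C4–C5 at the alkyne level C6 is propargylic, which is the retron of a [2,3]-Wittig shift across a C6–O–C12 ether bridge.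

## Logic of the disconnections

31 ⇒ 29 + 30. The O8–acyl bond is cut first. The senecioate is the ester most easily damaged by base, so it goes on last. This removes five carbons and reduces ester differentiation to a question of order. The forward step must acylate a hindered secondary alcohol without acid (oxirane) and without a free alkoxide (acetate shift).

29 ⇒ 28 ⇒ 27. The O8–Si bond is re-formed and the O6–acetyl bond is cut. A silyl ether on O8 keeps the two oxygens distinct, so the acetate can be placed on O6 alone. The forward desilylation must be buffered so that the acetate stays on O6.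

27 ⇒ 26 ⇒ 25. The C6–H bond and the two C–O bonds of the oxirane are cut. A conjugated enone is the one array from which both can be made with chemoselectivity over C1=C10, because a nucleophilic oxidant touches only the conjugated alkene. Three stereocentres (C4, C5, C6) disappear and only C7 and C8 remain. The forward steps need face-selective peroxide attack with retention of the cis geometry, then chelation-controlled hydride delivery.

25 ⇒ 24 ⇒ 23 ⇒ 22. The C11–C12 alkene is restored, the C4–C15 bond is cut and C6 is taken to the carbinol level. Adding methyl to an alkyne gives the 4Z geometry by syn addition and makes C6 propargylic; isopropenyl is what a [2,3] shift delivers. C15 is removed and the C6 configuration becomes irrelevant. The forward steps need a Z-selective cuprate addition, a hydrogenation that picks the 1,1-disubstituted alkene, and an oxidation that leaves the β,γ-alkene in place.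

22 ⇒ 20 (key). C6–C7 is cut and O–C12 is reconnected. This turns a difficult ten-membered carbocyclisation into the contraction of a thirteen-membered ether that is closed by simple O-alkylation. One ring C–C bond and two stereocentres are removed and C8 is the only stereocentre left. The forward step needs lithiation at C6 only and attack on one face of the C7=C11 alkene, which the Z geometry and the C8 silyloxy group must provide.

20 ⇒ 19 ⇒ 18 ⇒ 16 ⇒ 15. The O–C12 bond is cut, with the propargylic oxygen as nucleophile and C12 as allylic chloride. The reverse polarity would place an alkoxide 1,4 to the C8 silyl ether across a Z alkene and invite silyl migration. The chain becomes acyclic. The two termini must be unmasked one after the other, which calls for three different oxygen protections (primary silyl on O12, secondary silyl on O8, 4-methoxybenzyl on O6).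

15 ⇒ 9 + 13. The C1–C2 sp2–sp3 bond is cut. It divides the chain into two pieces of similar size and can be formed with retention of alkene geometry. The forward hydroboration must take the terminal alkene of 13 and leave its alkyne.

13 ⇒ 11 + 12, and 11 ⇒ 10. The C3–C4 sp2–sp bond and the benzylic O–C bond are cut, which leads to two commodity chemicals. The only demand is clean cross-coupling of a volatile vinyl halide.

9 ⇒ 7 ⇒ 6. The C10–C14 and C1–I bonds are cut together (syn carbometalation of a terminal alkyne), then the O8–Si bond. The E geometry of C1=C10 follows from the mechanism and needs no selection. The forward step needs complete regiocontrol (metal on the terminal carbon).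

6 ⇒ 4 + 5. The C8–C9 bond is cut. C8 is the only stereocentre that needs an external chiral influence, and aldehyde propargylation can be made catalytic and enantioselective. Both pieces are achiral. The forward step needs Si-face delivery and must leave the Z enal intact.

4 ⇒ 3 ⇒ 2 ⇒ 1. Only functional groups change. The Z geometry of C7=C11 is inherited from the five-membered lactone and never has to be made selectively. The forward steps must avoid relactonisation and Z to E isomerisation.

## Other disconnections considered

Alternative 1: The ring bonds C5–C10 and C1–C4 are reconnected and C4–C5 and C1–C10 are cut, which leads to the cyclohexenone A2 and methyl cyclobut-1-ene-1-carboxylate A3. In the forward sense, irradiation of A2 with A3 forms C4–C5 and C1–C10 and gives the cis-anti-cis head-to-head tricyclic ketone A1, whose two π-face isomers converge once the cyclobutane carbons become sp2. Thermal cycloreversion of the bicyclo[2.2.0]hexane core then opens the ten-membered 1(10),4-dien-6-one.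
- In its favour: all ten ring carbons are assembled in one step from two small rings. C7 and C8 are set on a six-membered ring, which for the C7/C8 relation is the equal or the better of the chosen plan. The number of steps to the ring is lower, which is better.
- Against it: C15 arrives as an ester and has to be reduced to a methyl group in the presence of the C6 ketone. The photoaddition has a head-to-head/head-to-tail question. Both alkene geometries are dictated by the ring fusion in one thermal event and cannot be tuned separately to 1(10)E and 4Z. The 1,5-diene product can undergo Cope rearrangement to a divinylcyclohexane at the temperature needed.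
- Comparison: the chosen plan fixes 1(10)E by carbometalation and 4Z by cuprate addition, each by mechanism, and brings in C15 directly as methyl, at the price of a longer linear sequence.

Alternative 2: C8–C9 is cut while C1–C6 is reconnected, so the ring is traced to a cyclohexenol with two alkenyl groups on adjacent carbons. In the forward sense, the potassium alkoxide undergoes an anionic oxy-Cope [3,3] shift that expands the six-membered ring to the ten-membered dienone A4.
- In its favour: A4 is the 4-methoxybenzyl analogue of 25 and could enter the chosen end game at step 18 after a handful of steps instead of seventeen. On step economy it is clearly better. The 4Z alkene comes from the cyclohexene and 1(10)E from the chair transition state, which is equal in control of alkene geometry. Both plans rest on an anion-accelerated sigmatropic shift, which is equal in mechanistic reliability.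
- Against it: C7 is the enolate carbon of the product and is set only on protonation, not in the bond-forming event. C8 depends on the geometry of an alkoxy-substituted alkenyl metal reagent that must be made geometrically pure and added face-selectively to a hindered, enolisable enone. The absolute configuration hangs on an epimerisable stereocentre of that enone.
- Comparison: the chosen plan is much longer but sets C8 by a catalyst and C7 in the C–C bond-forming step under control of C8.

Alternative 3: C9–C10 is cut. In the forward sense, Ni(cod)2 with a phosphine and BEt3 would couple the methyl-substituted alkyne carbon C10 with the terminal carbon C9 of a C8–C9 epoxide, forming the ring, the E C1=C10 alkene and the C8 alcohol at once. The product A5 is identical with 29.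
- In its favour: A5 is one acylation from the target, so the end game is shorter, which is better. The E geometry follows from syn addition across the alkyne, which is equal. C8 comes from an enantiopure terminal epoxide with no question of catalyst sense, which is equal or better.
- Against it: the reductive alkyne–epoxide coupling is established for intermolecular cases and small rings, and closing a ten-membered ring with an endocyclic E alkene in the bond-forming step has no close precedent. The substrate already carries the trisubstituted 4,5-oxirane and the acetate, which zerovalent nickel and the Lewis acidic borane may attack. Four contiguous stereocentres (C4–C7) must be built on an open chain beforehand.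
- Comparison: the chosen plan closes the ring early on a simple substrate by a precedented contraction and uses the ring to set C4–C6, at the cost of a longer end game.

Key step: step 14

Remarks on the chemistry, one line each:
- Ring carbons carry germacrane numbers (C1–C15) in all discussion, also in open-chain precursors; systematic names are in the list.
- The C4 methyl group is delivered by cuprate addition to the ynone 23; the Z enone 24 is the product of that step, not its substrate.
- Numbered non-isolated intermediates are those that wait in the flask for a second reagent (8, 14, 17) and the carbanion of the key step (21); metal alkoxides and enolates that are only protonated on work-up and acyl-transfer intermediates are not numbered.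
- Compounds 5 and 30 and both antipodes of the phosphoric acid TRIP are taken to be commercial.

## Route

Step 1
Reactants: 1 4-methylfuran-2(5H)-one
Product: 2 (2Z)-4-hydroxy-N-methoxy-N,3-dimethylbut-2-enamide
Conditions: MeNH(OMe)·HCl, AlMe3, CH2Cl2, 0 °C → rt
Reagents that add atoms: N,O-dimethylhydroxylamine hydrochloride, CNOC.Cl
Why: Aminolysis of the lactone by the aluminium amide (Weinreb amide formation) opens the ring at the acyl carbon only, so the ring alkene becomes the Z alkene C7=C11 of the chain without ever being broken. Compound 2 relactonises easily and is silylated without purification.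

Step 2
Reactants: 2 (2Z)-4-hydroxy-N-methoxy-N,3-dimethylbut-2-enamide
Product: 3 (2Z)-4-[(tert-butyldimethylsilyl)oxy]-N-methoxy-N,3-dimethylbut-2-enamide
Conditions: TBSCl, imidazole, DMF, 0 °C
Reagents that add atoms: tert-butyldimethylsilyl chloride, CC(C)(C)[Si](C)(C)Cl
Why: Silylation of a primary alcohol under imidazole catalysis; no alkoxide is formed, so the amide is not displaced back to the lactone.

Step 3
Reactants: 3 (2Z)-4-[(tert-butyldimethylsilyl)oxy]-N-methoxy-N,3-dimethylbut-2-enamide
Product: 4 (2Z)-4-[(tert-butyldimethylsilyl)oxy]-3-methylbut-2-enal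
Conditions: i-Bu2AlH, THF, −78 °C; aq. KNaC4H4O6
Reagents that add atoms: none
Why: Hydride reduction of a Weinreb amide stops at the chelated aluminium hemiaminal and releases the aldehyde only on work-up. The low temperature and neutral tartrate work-up avoid Z to E isomerisation of the enal.

Step 4
Reactants: 4 (2Z)-4-[(tert-butyldimethylsilyl)oxy]-3-methylbut-2-enal; 5 allenylboronic acid pinacol ester
Product: 6 (4S,5Z)-7-[(tert-butyldimethylsilyl)oxy]-6-methylhept-5-en-1-yn-4-ol
Conditions: (S)-TRIP phosphoric acid (10 mol %), 4 Å MS, toluene, −20 °C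
Reagents that add atoms: none
Why: Chiral phosphoric acid-catalysed propargylation of an aldehyde with an allenylboronate (SE2' transfer through a closed six-membered transition state in which the acid binds a boronate oxygen and the formyl hydrogen); conjugated aldehydes are good substrates. The S catalyst is the antipode expected to deliver C9 to the Si face of C8 and so set 8S (4S in the chain name); the enantiomeric purity of 6 is measured here, and the R catalyst is used instead if the sense proves opposite.

Step 5
Reactants: 6 (4S,5Z)-7-[(tert-butyldimethylsilyl)oxy]-6-methylhept-5-en-1-yn-4-ol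
Product: 7 (4S,5Z)-4,7-bis[(tert-butyldimethylsilyl)oxy]-6-methylhept-5-en-1-yne
Conditions: TBSCl, imidazole, DMAP (cat.), DMF, rt
Reagents that add atoms: tert-butyldimethylsilyl chloride, CC(C)(C)[Si](C)(C)Cl
Why: Silylation of the secondary alcohol; the O8 silyl ether later serves as the stereocontrolling group of the key step and survives to step 21.

Step 6
Reactants: 7 (4S,5Z)-4,7-bis[(tert-butyldimethylsilyl)oxy]-6-methylhept-5-en-1-yne
Product: 9 (1E,4S,5Z)-4,7-bis[(tert-butyldimethylsilyl)oxy]-1-iodo-2,6-dimethylhepta-1,5-diene, via alkenyldimethylalane 8 (not isolated)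
Conditions: AlMe3, Cp2ZrCl2, H2O (1.5 equiv), CH2Cl2, −20 °C → 0 °C; then I2, THF, −30 → 0 °C
Reagents that add atoms: trimethylaluminium, C[Al](C)C; iodine, II
Why: Zirconium-catalysed syn methylalumination of the terminal alkyne (Negishi carboalumination) puts aluminium on the terminal carbon and methyl C14 on C10. Iodinolysis of the C–Al bond with retention gives the E alkenyl iodide, which fixes the 1(10)E geometry; water acceleration lets the reaction run cold, where both silyl ethers are safe.

Step 7
Reactants: 10 prop-2-yn-1-ol
Product: 11 1-methoxy-4-[(prop-2-yn-1-yloxy)methyl]benzene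
Conditions: NaH, 4-methoxybenzyl chloride, n-Bu4NI (cat.), THF, 0 °C → rt
Reagents that add atoms: 4-methoxybenzyl chloride, COc1ccc(CCl)cc1
Why: Williamson etherification; one equivalent of NaH deprotonates only the hydroxyl group, which is far more acidic than the alkyne C–H.

Step 8
Reactants: 11 1-methoxy-4-[(prop-2-yn-1-yloxy)methyl]benzene; 12 bromoethene
Product: 13 1-methoxy-4-[(pent-4-en-2-yn-1-yloxy)methyl]benzene
Conditions: PdCl2(PPh3)2 (2 mol %), CuI (4 mol %), i-Pr2NH, THF, 0 °C → rt
Reagents that add atoms: none
Why: Sonogashira coupling of a terminal alkyne with a vinyl bromide gives the conjugated enyne (C2–C6 of the ring); the benzylic ether is inert.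

Step 9
Reactants: 9 (1E,4S,5Z)-4,7-bis[(tert-butyldimethylsilyl)oxy]-1-iodo-2,6-dimethylhepta-1,5-diene; 13 1-methoxy-4-[(pent-4-en-2-yn-1-yloxy)methyl]benzene
Product: 15 (2Z,4S,6E)-1,4-bis[(tert-butyldimethylsilyl)oxy]-12-[(4-methoxybenzyl)oxy]-2,6-dimethyldodeca-2,6-dien-10-yne, via B-alkyl-9-BBN 14 (not isolated)
Conditions: 13, 9-BBN, THF, 0 °C → rt; then 9, PdCl2(dppf) (5 mol %), AsPh3, aq. K3PO4, DMF, rt
Reagents that add atoms: none
Why: 9-BBN adds to the monosubstituted alkene of 13 with boron on the terminal carbon and leaves the internal alkyne alone, since terminal alkenes react far faster than internal alkynes with this borane. B-alkyl Suzuki–Miyaura coupling of 14 with the alkenyl iodide forms C1–C2 with retention of the E geometry; the silyl and benzyl ethers are inert to zerovalent palladium.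

Step 10
Reactants: 15 (2Z,4S,6E)-1,4-bis[(tert-butyldimethylsilyl)oxy]-12-[(4-methoxybenzyl)oxy]-2,6-dimethyldodeca-2,6-dien-10-yne
Product: 16 (2Z,4S,6E)-4-[(tert-butyldimethylsilyl)oxy]-12-[(4-methoxybenzyl)oxy]-2,6-dimethyldodeca-2,6-dien-10-yn-1-ol
Conditions: HF·pyridine, pyridine, THF, 0 °C
Reagents that add atoms: none
Why: Buffered HF cleaves the unhindered primary silyl ether on O12 much faster than the secondary one on O8; the 4-methoxybenzyl ether is untouched.

Step 11
Reactants: 16 (2Z,4S,6E)-4-[(tert-butyldimethylsilyl)oxy]-12-[(4-methoxybenzyl)oxy]-2,6-dimethyldodeca-2,6-dien-10-yn-1-ol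
Product: 18 (2Z,4S,6E)-4-[(tert-butyldimethylsilyl)oxy]-1-chloro-12-[(4-methoxybenzyl)oxy]-2,6-dimethyldodeca-2,6-dien-10-yne, via allylic mesylate 17 (not isolated)
Conditions: MsCl, 2,4,6-collidine, LiCl, DMF, 0 °C
Reagents that add atoms: lithium chloride, [Li+].[Cl-]
Why: Mesylation and SN2 displacement by chloride in one pot give the primary allylic chloride without allylic transposition or loss of the Z geometry; the hindered pyridine base spares both ethers.

Step 12
Reactants: 18 (2Z,4S,6E)-4-[(tert-butyldimethylsilyl)oxy]-1-chloro-12-[(4-methoxybenzyl)oxy]-2,6-dimethyldodeca-2,6-dien-10-yne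
Product: 19 (6E,9S,10Z)-9-[(tert-butyldimethylsilyl)oxy]-12-chloro-7,11-dimethyldodeca-6,10-dien-2-yn-1-ol
Conditions: DDQ, CH2Cl2–pH 7 buffer, 0 °C
Reagents that add atoms: none
Why: Oxidative cleavage of the 4-methoxybenzyl ether (hydride abstraction, then hydrolysis of the oxocarbenium ion) under neutral conditions leaves the allylic chloride, the silyl ether, the alkenes and the alkyne alone.

Step 13
Reactants: 19 (6E,9S,10Z)-9-[(tert-butyldimethylsilyl)oxy]-12-chloro-7,11-dimethyldodeca-6,10-dien-2-yn-1-ol
Product: 20 (3Z,5S,7E)-5-[(tert-butyldimethylsilyl)oxy]-3,7-dimethyl-1-oxacyclotrideca-3,7-dien-11-yne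
Conditions: EtMgBr, THF, 0 °C; then slow addition to THF–HMPA, 60 °C, final 0.003 M
Reagents that add atoms: none
Why: Intramolecular Williamson etherification of a magnesium propargylic alkoxide on a primary allylic chloride; two alkenes and an alkyne leave the chain few rotors, and high dilution suppresses dimers. The weakly basic magnesium alkoxide avoids elimination of HCl and propargyl–allene isomerisation.

Step 14
Reactants: 20 (3Z,5S,7E)-5-[(tert-butyldimethylsilyl)oxy]-3,7-dimethyl-1-oxacyclotrideca-3,7-dien-11-yne
Product: 22 (1R,6E,9S,10S)-9-[(tert-butyldimethylsilyl)oxy]-7-methyl-10-(prop-1-en-2-yl)cyclodec-6-en-2-yn-1-ol, via C6-lithiated ether 21 (not isolated)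
Conditions: n-BuLi (1.5 equiv), THF–hexane, −78 → −20 °C; then H2O
Reagents that add atoms: none
Why: n-BuLi removes a proton from C6, the only C–H that is both propargylic and α to oxygen, to give 21. The carbanion then undergoes a concerted suprafacial [2,3]-sigmatropic (Wittig) shift through a five-membered envelope C6–O–C12–C11=C7: C6–C7 forms, O–C12 breaks, C11=C12 appears and the ether oxygen becomes the C6 alkoxide. The closest known reaction type is the ring contraction of thirteen-membered propargylic allylic ethers to cyclodec-en-ynols. The ten-membered carbocycle is closed by excision of the O–C12–C11 unit from the thirteen-membered ring; seen from the new ring the bond formation is 10-exo-trig (C7 becomes a ring atom, C11 stays outside), and the entropic cost was paid earlier in the ether closure. C7 is controlled by C8: in the Z alkene H8 must lie in the alkene plane to avoid allylic 1,3-strain with C12H2, so one face carries the silyloxy group and the other C9, and the carbanion adds anti to the C–O bond (less hindered and stereoelectronically favoured for a nucleophile), which places isopropenyl trans to the silyloxy group. C6 is controlled by the Z geometry of the allylic ether, which in the envelope should give hydroxyl and isopropenyl cis on the ring; this centre is removed in step 15, so only C7 has to be right. The step needs site-selective lithiation (C6 over the allylic C12 and the propargylic C3), secured by the double activation of C6, and [2,3] over [1,2] shift, secured by the low temperature and the allowed five-membered transition state. The silyl ether, both trisubstituted alkenes and the internal alkyne are inert to n-BuLi at these temperatures.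

Step 15
Reactants: 22 (1R,6E,9S,10S)-9-[(tert-butyldimethylsilyl)oxy]-7-methyl-10-(prop-1-en-2-yl)cyclodec-6-en-2-yn-1-ol
Product: 23 (6E,9S,10R)-9-[(tert-butyldimethylsilyl)oxy]-7-methyl-10-(prop-1-en-2-yl)cyclodec-6-en-2-yn-1-one
Conditions: Dess–Martin periodinane, NaHCO3, CH2Cl2, 0 °C → rt
Reagents that add atoms: none
Why: Dess–Martin oxidation of the propargylic alcohol under buffered, non-basic conditions keeps the β,γ-isopropenyl alkene out of conjugation and C7 unepimerised; the crude ynone is used at once. The C6 stereocentre is erased on purpose.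

Step 16
Reactants: 23 (6E,9S,10R)-9-[(tert-butyldimethylsilyl)oxy]-7-methyl-10-(prop-1-en-2-yl)cyclodec-6-en-2-yn-1-one
Product: 24 (1(10)E,4Z,7R,8S)-8-[(tert-butyldimethylsilyl)oxy]germacra-1(10),4,11-trien-6-one
Conditions: Me2CuLi (from MeLi and CuI), Et2O, −78 °C; then aq. NH4Cl
Reagents that add atoms: lithium dimethylcuprate, [Li+].C[Cu-]C
Why: Conjugate addition of the cuprate to the ynone: syn carbocupration then protonation puts methyl C15 and H5 cis, i.e. C3 and C6 cis (4Z), which is also the less strained enone in a ten-membered ring. The cuprate does not add to unactivated alkenes or to the β,β-disubstituted product, and is too weakly basic to enolise C7 at −78 °C.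

Step 17
Reactants: 24 (1(10)E,4Z,7R,8S)-8-[(tert-butyldimethylsilyl)oxy]germacra-1(10),4,11-trien-6-one
Product: 25 (1(10)E,4Z,7R,8S)-8-[(tert-butyldimethylsilyl)oxy]germacra-1(10),4-dien-6-one
Conditions: H2 (1 atm), RhCl(PPh3)3 (10 mol %), benzene, rt
Reagents that add atoms: none
Why: Homogeneous hydrogenation with RhCl(PPh3)3 reduces the unhindered 1,1-disubstituted isopropenyl alkene far faster than the two trisubstituted alkenes, one of which is conjugated. Removing the allylic activation of H7 here also protects C7 in the following steps.

Step 18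
Reactants: 25 (1(10)E,4Z,7R,8S)-8-[(tert-butyldimethylsilyl)oxy]germacra-1(10),4-dien-6-one
Product: 26 (1(10)E,4S,5S,7R,8S)-8-[(tert-butyldimethylsilyl)oxy]-4,5-epoxygermacr-1(10)-en-6-one
Conditions: t-BuOOH, KH, THF, −20 → 0 °C
Reagents that add atoms: tert-butyl hydroperoxide, CC(C)(C)OO
Why: Nucleophilic (Weitz–Scheffer) epoxidation: the tert-butyl peroxide anion adds to C4 of the enone only and the enolate closes on oxygen, so the isolated C1=C10 alkene is untouched and the ring holds C3 and C6 cis during closure. Attack on the outer face of the twisted enone, with the C7 and C8 substituents pointing outward, should give the 4S,5S oxirane; the anhydrous peroxide salt is too weak a base to epimerise C7 or eliminate the β-silyloxy group at this temperature.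

Step 19
Reactants: 26 (1(10)E,4S,5S,7R,8S)-8-[(tert-butyldimethylsilyl)oxy]-4,5-epoxygermacr-1(10)-en-6-one
Product: 27 (1(10)E,4S,5R,6R,7S,8S)-8-[(tert-butyldimethylsilyl)oxy]-4,5-epoxygermacr-1(10)-en-6-ol
Conditions: Zn(BH4)2, Et2O, −20 → 0 °C
Reagents that add atoms: none
Why: Zinc chelates the carbonyl and oxirane oxygens, and hydride attacks C6 from the side away from the oxirane carbon C4, which in the rotamer with H7 eclipsing the carbonyl is also the side away from the isopropyl group. This should give the anti (erythro) epoxy alcohol, 6R, with oxirane oxygen, hydroxyl and isopropyl on one face; the reagent spares the oxirane and the silyl ether.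

Step 20
Reactants: 27 (1(10)E,4S,5R,6R,7S,8S)-8-[(tert-butyldimethylsilyl)oxy]-4,5-epoxygermacr-1(10)-en-6-ol
Product: 28 (1(10)E,4S,5R,6R,7S,8S)-8-[(tert-butyldimethylsilyl)oxy]-4,5-epoxygermacr-1(10)-en-6-yl acetate
Conditions: Ac2O, pyridine, DMAP (cat.), CH2Cl2, rt
Reagents that add atoms: acetic anhydride, CC(=O)OC(C)=O
Why: DMAP-catalysed acetylation of the only free hydroxyl group under basic, acid-free conditions that cannot trigger transannular opening of the oxirane.

Step 21
Reactants: 28 (1(10)E,4S,5R,6R,7S,8S)-8-[(tert-butyldimethylsilyl)oxy]-4,5-epoxygermacr-1(10)-en-6-yl acetate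
Product: 29 (1(10)E,4S,5R,6R,7R,8S)-4,5-epoxy-8-hydroxygermacr-1(10)-en-6-yl acetate
Conditions: TBAF, AcOH (1:1), THF, 0 °C → rt
Reagents that add atoms: none
Why: Fluoride cleaves the secondary silyl ether; acetic acid buffers the liberated alkoxide so that the acetate neither shifts from O6 to O8 nor is cleaved, and the medium is not acidic enough to open the oxirane.

Step 22
Reactants: 29 (1(10)E,4S,5R,6R,7R,8S)-4,5-epoxy-8-hydroxygermacr-1(10)-en-6-yl acetate; 30 3-methylbut-2-enoic acid
Product: 31 (1(10)E,4S,5R,6R,7R,8S)-6-acetoxy-4,5-epoxygermacr-1(10)-en-8-yl 3-methylbut-2-enoate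
Conditions: DCC, DMAP (cat.), CH2Cl2, 0 °C → rt
Reagents that add atoms: none
Why: Carbodiimide esterification with DMAP catalysis (Steglich) acylates the hindered C8 alcohol under near-neutral conditions. Using the free acid avoids the acid chloride/amine combination that can move the senecioate double bond out of conjugation; 31 is purified on base-washed silica.

## Compound list

1 | 4-methylfuran-2(5H)-one | CC1=CC(=O)OC1 | starting material
2 | (2Z)-4-hydroxy-N-methoxy-N,3-dimethylbut-2-enamide | OC/C(C)=C\C(=O)N(C)OC | intermediate
3 | (2Z)-4-[(tert-butyldimethylsilyl)oxy]-N-methoxy-N,3-dimethylbut-2-enamide | CC(C)(C)[Si](C)(C)OC/C(C)=C\C(=O)N(C)OC | intermediate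
4 | (2Z)-4-[(tert-butyldimethylsilyl)oxy]-3-methylbut-2-enal | CC(C)(C)[Si](C)(C)OC/C(C)=C\C=O | intermediate
5 | allenylboronic acid pinacol ester, 4,4,5,5-tetramethyl-2-(propa-1,2-dien-1-yl)-1,3,2-dioxaborolane | C=C=CB1OC(C)(C)C(C)(C)O1 | starting material
6 | (4S,5Z)-7-[(tert-butyldimethylsilyl)oxy]-6-methylhept-5-en-1-yn-4-ol | CC(C)(C)[Si](C)(C)OC/C(C)=C\[C@@H](O)CC#C | intermediate
7 | (4S,5Z)-4,7-bis[(tert-butyldimethylsilyl)oxy]-6-methylhept-5-en-1-yne | CC(C)(C)[Si](C)(C)OC/C(C)=C\[C@@H](O[Si](C)(C)C(C)(C)C)CC#C | intermediate
8 | [(1E,4S,5Z)-4,7-bis[(tert-butyldimethylsilyl)oxy]-2,6-dimethylhepta-1,5-dien-1-yl]dimethylalane | CC(C)(C)[Si](C)(C)OC/C(C)=C\[C@@H](O[Si](C)(C)C(C)(C)C)C/C(C)=C/[Al](C)C | intermediate (not isolated)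
9 | (1E,4S,5Z)-4,7-bis[(tert-butyldimethylsilyl)oxy]-1-iodo-2,6-dimethylhepta-1,5-diene | CC(C)(C)[Si](C)(C)OC/C(C)=C\[C@@H](O[Si](C)(C)C(C)(C)C)C/C(C)=C/I | intermediate
10 | prop-2-yn-1-ol (propargyl alcohol) | C#CCO | starting material
11 | 1-methoxy-4-[(prop-2-yn-1-yloxy)methyl]benzene | C#CCOCc1ccc(OC)cc1 | intermediate
12 | bromoethene (vinyl bromide) | C=CBr | starting material
13 | 1-methoxy-4-[(pent-4-en-2-yn-1-yloxy)methyl]benzene | C=CC#CCOCc1ccc(OC)cc1 | intermediate
14 | 9-{5-[(4-methoxybenzyl)oxy]pent-3-yn-1-yl}-9-borabicyclo[3.3.1]nonane | COc1ccc(COCC#CCCB2C3CCCC2CCC3)cc1 | intermediate (not isolated)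
15 | (2Z,4S,6E)-1,4-bis[(tert-butyldimethylsilyl)oxy]-12-[(4-methoxybenzyl)oxy]-2,6-dimethyldodeca-2,6-dien-10-yne | CC(C)(C)[Si](C)(C)OC/C(C)=C\[C@@H](O[Si](C)(C)C(C)(C)C)C/C(C)=C/CCC#CCOCc1ccc(OC)cc1 | intermediate
16 | (2Z,4S,6E)-4-[(tert-butyldimethylsilyl)oxy]-12-[(4-methoxybenzyl)oxy]-2,6-dimethyldodeca-2,6-dien-10-yn-1-ol | OC/C(C)=C\[C@@H](O[Si](C)(C)C(C)(C)C)C/C(C)=C/CCC#CCOCc1ccc(OC)cc1 | intermediate
17 | (2Z,4S,6E)-4-[(tert-butyldimethylsilyl)oxy]-12-[(4-methoxybenzyl)oxy]-2,6-dimethyldodeca-2,6-dien-10-yn-1-yl methanesulfonate | CS(=O)(=O)OC/C(C)=C\[C@@H](O[Si](C)(C)C(C)(C)C)C/C(C)=C/CCC#CCOCc1ccc(OC)cc1 | intermediate (not isolated)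
18 | (2Z,4S,6E)-4-[(tert-butyldimethylsilyl)oxy]-1-chloro-12-[(4-methoxybenzyl)oxy]-2,6-dimethyldodeca-2,6-dien-10-yne | ClC/C(C)=C\[C@@H](O[Si](C)(C)C(C)(C)C)C/C(C)=C/CCC#CCOCc1ccc(OC)cc1 | intermediate
19 | (6E,9S,10Z)-9-[(tert-butyldimethylsilyl)oxy]-12-chloro-7,11-dimethyldodeca-6,10-dien-2-yn-1-ol | ClC/C(C)=C\[C@@H](O[Si](C)(C)C(C)(C)C)C/C(C)=C/CCC#CCO | intermediate
20 | (3Z,5S,7E)-5-[(tert-butyldimethylsilyl)oxy]-3,7-dimethyl-1-oxacyclotrideca-3,7-dien-11-yne | C1OC/C(C)=C\[C@@H](O[Si](C)(C)C(C)(C)C)C/C(C)=C/CCC#C1 | intermediate
21 | (3Z,5S,7E)-5-[(tert-butyldimethylsilyl)oxy]-13-lithio-3,7-dimethyl-1-oxacyclotrideca-3,7-dien-11-yne | [Li]C1OC/C(C)=C\[C@@H](O[Si](C)(C)C(C)(C)C)C/C(C)=C/CCC#C1 | intermediate (not isolated)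
22 | (1R,6E,9S,10S)-9-[(tert-butyldimethylsilyl)oxy]-7-methyl-10-(prop-1-en-2-yl)cyclodec-6-en-2-yn-1-ol; germacrane numbering 1(10)E,6R,7S,8S | O[C@@H]1[C@H](C(C)=C)[C@@H](O[Si](C)(C)C(C)(C)C)C/C(C)=C/CCC#C1 | intermediate
23 | (6E,9S,10R)-9-[(tert-butyldimethylsilyl)oxy]-7-methyl-10-(prop-1-en-2-yl)cyclodec-6-en-2-yn-1-one | O=C1[C@H](C(C)=C)[C@@H](O[Si](C)(C)C(C)(C)C)C/C(C)=C/CCC#C1 | intermediate
24 | (1(10)E,4Z,7R,8S)-8-[(tert-butyldimethylsilyl)oxy]germacra-1(10),4,11-trien-6-one | O=C1[C@H](C(C)=C)[C@@H](O[Si](C)(C)C(C)(C)C)C/C(C)=C/CC/C(C)=C\1 | intermediate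
25 | (1(10)E,4Z,7R,8S)-8-[(tert-butyldimethylsilyl)oxy]germacra-1(10),4-dien-6-one | O=C1[C@H](C(C)C)[C@@H](O[Si](C)(C)C(C)(C)C)C/C(C)=C/CC/C(C)=C\1 | intermediate
26 | (1(10)E,4S,5S,7R,8S)-8-[(tert-butyldimethylsilyl)oxy]-4,5-epoxygermacr-1(10)-en-6-one | O=C1[C@H](C(C)C)[C@@H](O[Si](C)(C)C(C)(C)C)C/C(C)=C/CC[C@]2(C)O[C@H]12 | intermediate
27 | (1(10)E,4S,5R,6R,7S,8S)-8-[(tert-butyldimethylsilyl)oxy]-4,5-epoxygermacr-1(10)-en-6-ol | O[C@@H]1[C@H](C(C)C)[C@@H](O[Si](C)(C)C(C)(C)C)C/C(C)=C/CC[C@]2(C)O[C@H]12 | intermediate
28 | (1(10)E,4S,5R,6R,7S,8S)-8-[(tert-butyldimethylsilyl)oxy]-4,5-epoxygermacr-1(10)-en-6-yl acetate | CC(=O)O[C@@H]1[C@H](C(C)C)[C@@H](O[Si](C)(C)C(C)(C)C)C/C(C)=C/CC[C@]2(C)O[C@H]12 | intermediate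
29 | (1(10)E,4S,5R,6R,7R,8S)-4,5-epoxy-8-hydroxygermacr-1(10)-en-6-yl acetate | CC(=O)O[C@@H]1[C@H](C(C)C)[C@@H](O)C/C(C)=C/CC[C@]2(C)O[C@H]12 | intermediate
30 | 3-methylbut-2-enoic acid (senecioic acid) | CC(C)=CC(=O)O | starting material
31 | (1(10)E,4S,5R,6R,7R,8S)-6-acetoxy-4,5-epoxygermacr-1(10)-en-8-yl 3-methylbut-2-enoate | CC(=O)O[C@@H]1[C@H](C(C)C)[C@@H](OC(=O)C=C(C)C)C/C(C)=C/CC[C@]2(C)O[C@H]12 | target

## Step count and least certain steps

Total: 22 steps (20 in the main line, 2 in the side branch that makes 13). Longest linear sequence: 20 steps (steps 1–6 and 9–22).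

**Step 14 (key step).** The most likely failures are insufficient discrimination between the two faces of the C7=C11 alkene, or a slow rearrangement that lets the [1,2]-shift and lithiation at C12 compete, because the macrocycle may hold the carbanion away from C7. The fallback forms the same C6–C7 bond by carbonyl allylation instead of a sigmatropic shift; it sets out from 19 and comes back at 23. Oxidation of 19 with activated MnO2 would give the ynal (6E,9S,10Z)-9-[(tert-butyldimethylsilyl)oxy]-12-chloro-7,11-dimethyldodeca-6,10-dien-2-ynal F1. Treatment of F1 with CrCl2 and catalytic LiI in THF–DMF at high dilution (intramolecular Nozaki–Hiyama–Kishi allylation, attack through the γ-carbon C7) should close the ten-membered ring to the C6 epimer of 22, (1S,6E,9S,10S)-9-[(tert-butyldimethylsilyl)oxy]-7-methyl-10-(prop-1-en-2-yl)cyclodec-6-en-2-yn-1-ol F2, alone or mixed with 22. C8 is again the only controlling centre, and the sense at C7 would have to be confirmed. Either C6 epimer gives 23 under the conditions of step 15.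

**Step 13.** The thirteen-membered ring has to form against entropy, so intermolecular alkylation to dimers and oligomers, or loss of HCl from the allylic chloride, may outrun ring closure. The fallback makes the ether bond intermolecularly and closes the ring at C1–C2; it sets out from 9 and comes back at 20. Selective cleavage of the primary silyl ether of 9 (HF·pyridine, pyridine) would give (2Z,4S,6E)-4-[(tert-butyldimethylsilyl)oxy]-7-iodo-2,6-dimethylhepta-2,6-dien-1-ol F3. MsCl, collidine and LiCl would convert F3 into tert-butyl{[(1E,4S,5Z)-7-chloro-1-iodo-2,6-dimethylhepta-1,5-dien-4-yl]oxy}dimethylsilane F4. Sonogashira coupling of 10 with 12 gives pent-4-en-2-yn-1-ol F5, whose sodium alkoxide (NaH, THF) would displace the chloride of F4 to give tert-butyl{[(1E,4S,5Z)-1-iodo-2,6-dimethyl-7-(pent-4-en-2-yn-1-yloxy)hepta-1,5-dien-4-yl]oxy}dimethylsilane F6. Hydroboration of the terminal alkene of F6 with 9-BBN gives the 9-BBN adduct of F6, 9-{5-[(2Z,4S,6E)-4-[(tert-butyldimethylsilyl)oxy]-7-iodo-2,6-dimethylhepta-2,6-dien-1-yl]oxypent-3-yn-1-yl}-9-borabicyclo[3.3.1]nonane F7. Intramolecular B-alkyl Suzuki–Miyaura coupling of F7 (PdCl2(dppf), AsPh3, Cs2CO3, DMF–THF–H2O, high dilution) would then close the macrocycle 20.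

**Step 9.** The hydroboration may partly attack the conjugated alkyne or place boron on the internal alkene carbon, since the alkene is conjugated and less electron-rich than a simple terminal alkene; the coupling would then give isomer mixtures. The fallback replaces the borane by a homopropargylic zinc reagent made without any hydroboration; it sets out from 11 and comes back at 15. Lithiation of 11 (n-BuLi) and opening of ethylene oxide with BF3·OEt2 would give 5-[(4-methoxybenzyl)oxy]pent-3-yn-1-ol F8. I2, PPh3 and imidazole would convert F8 into 1-{[(5-iodopent-2-yn-1-yl)oxy]methyl}-4-methoxybenzene F9. Zinc insertion (Zn, LiCl, THF) gives {5-[(4-methoxybenzyl)oxy]pent-3-yn-1-yl}zinc iodide F10, and Negishi coupling of F10 with 9 (PdCl2(dppf), THF) would give 15.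

**Step 18.** Peroxide attack may not discriminate well between the two faces of the enone, because the selectivity rests only on the ring conformation. Bond rotation in the intermediate enolate may erode the cis geometry, and the basic medium may epimerise C7 or eliminate the β-silyloxy group.

**Step 4.** Enantioselection may be incomplete with a β,β-disubstituted Z enal, and the acid catalyst may slowly isomerise the enal to its E form during the long reaction time. The fallback gives up asymmetric catalysis for resolution; it sets out from 4 and comes back at 6. Barbier propargylation of 4 (propargyl bromide, Zn, THF–aq. NH4Cl) would give racemic (5Z)-7-[(tert-butyldimethylsilyl)oxy]-6-methylhept-5-en-1-yn-4-ol F11. Kinetic resolution of F11 with a Burkholderia cepacia lipase and vinyl acetate should, by the empirical selectivity rule for secondary alcohols, acetylate the R antipode to (4R,5Z)-7-[(tert-butyldimethylsilyl)oxy]-6-methylhept-5-en-1-yn-4-yl acetate F12 and leave the S alcohol 6.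

## Further compounds

F1 | step 14 | (6E,9S,10Z)-9-[(tert-butyldimethylsilyl)oxy]-12-chloro-7,11-dimethyldodeca-6,10-dien-2-ynal | ClC/C(C)=C\[C@@H](O[Si](C)(C)C(C)(C)C)C/C(C)=C/CCC#CC=O
F2 | step 14 | (1S,6E,9S,10S)-9-[(tert-butyldimethylsilyl)oxy]-7-methyl-10-(prop-1-en-2-yl)cyclodec-6-en-2-yn-1-ol | O[C@H]1[C@H](C(C)=C)[C@@H](O[Si](C)(C)C(C)(C)C)C/C(C)=C/CCC#C1
F3 | step 13 | (2Z,4S,6E)-4-[(tert-butyldimethylsilyl)oxy]-7-iodo-2,6-dimethylhepta-2,6-dien-1-ol | OC/C(C)=C\[C@@H](O[Si](C)(C)C(C)(C)C)C/C(C)=C/I
F4 | step 13 | tert-butyl{[(1E,4S,5Z)-7-chloro-1-iodo-2,6-dimethylhepta-1,5-dien-4-yl]oxy}dimethylsilane | ClC/C(C)=C\[C@@H](O[Si](C)(C)C(C)(C)C)C/C(C)=C/I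
F5 | step 13 | pent-4-en-2-yn-1-ol | C=CC#CCO
F6 | step 13 | tert-butyl{[(1E,4S,5Z)-1-iodo-2,6-dimethyl-7-(pent-4-en-2-yn-1-yloxy)hepta-1,5-dien-4-yl]oxy}dimethylsilane | C=CC#CCOC/C(C)=C\[C@@H](O[Si](C)(C)C(C)(C)C)C/C(C)=C/I
F7 | step 13 | 9-{5-[(2Z,4S,6E)-4-[(tert-butyldimethylsilyl)oxy]-7-iodo-2,6-dimethylhepta-2,6-dien-1-yl]oxypent-3-yn-1-yl}-9-borabicyclo[3.3.1]nonane | C1CCC2CCCC1B2CCC#CCOC/C(C)=C\[C@@H](O[Si](C)(C)C(C)(C)C)C/C(C)=C/I
F8 | step 9 | 5-[(4-methoxybenzyl)oxy]pent-3-yn-1-ol | OCCC#CCOCc1ccc(OC)cc1
F9 | step 9 | 1-{[(5-iodopent-2-yn-1-yl)oxy]methyl}-4-methoxybenzene | ICCC#CCOCc1ccc(OC)cc1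
F10 | step 9 | {5-[(4-methoxybenzyl)oxy]pent-3-yn-1-yl}zinc iodide | I[Zn]CCC#CCOCc1ccc(OC)cc1
F11 | step 4 | racemic (5Z)-7-[(tert-butyldimethylsilyl)oxy]-6-methylhept-5-en-1-yn-4-ol | CC(C)(C)[Si](C)(C)OC/C(C)=C\C(O)CC#C
F12 | step 4 | (4R,5Z)-7-[(tert-butyldimethylsilyl)oxy]-6-methylhept-5-en-1-yn-4-yl acetate | CC(C)(C)[Si](C)(C)OC/C(C)=C\[C@H](OC(C)=O)CC#C
A1 | alternative 1 | methyl 8-[(tert-butyldimethylsilyl)oxy]-6-methyl-10-oxo-9-(propan-2-yl)tricyclo[4.4.0.0(2,5)]decane-2-carboxylate, cis-anti-cis head-to-head photoadduct | O=C1[C@@H]2[C@@]3(C(=O)OC)CC[C@H]3[C@]2(C)C[C@H](O[Si](C)(C)C(C)(C)C)[C@H]1C(C)C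
A2 | alternative 1 | (5S,6R)-5-[(tert-butyldimethylsilyl)oxy]-3-methyl-6-(propan-2-yl)cyclohex-2-en-1-one | O=C1C=C(C)C[C@H](O[Si](C)(C)C(C)(C)C)[C@H]1C(C)C
A3 | alternative 1 | methyl cyclobut-1-ene-1-carboxylate | COC(=O)C1=CCC1
A4 | alternative 2 | (1(10)E,4Z,7R,8S)-8-[(4-methoxybenzyl)oxy]germacra-1(10),4-dien-6-one | O=C1[C@H](C(C)C)[C@@H](OCc2ccc(OC)cc2)C/C(C)=C/CC/C(C)=C\1
A5 | alternative 3 | (1(10)E,4S,5R,6R,7R,8S)-4,5-epoxy-8-hydroxygermacr-1(10)-en-6-yl acetate, identical with 29 | CC(=O)O[C@@H]1[C@H](C(C)C)[C@@H](O)C/C(C)=C/CC[C@]2(C)O[C@H]12
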